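**Retrosynthetic overview**

1. Target 31 comes from alcohol 29 and umbelliferone (C11–O bond), after desulfonylation and desilylation of the bicyclic sulfone 27.
2. Sulfone 27 comes from the acyclic precursor 25 in one tin-hydride radical cascade that makes C5–C10 first (ring B) and then C2–C3 (ring A).
3. Enabling feature: in ring A (C1, C2, C3, C4, C5, C10) the two new bonds lie opposite each other, so the ring splits into a C3–C4–C5 unit whose ends are insulated by the quaternary C4, and a C10–C1–C2 allyl unit. C10 also belongs to ring B, so a 2-sulfonylallyl sulfone on C10–C1–C2 can accept a C5 radical at C10, lose PhSO2• and then offer C2 to a C3 radical.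
4. Precursor 25 comes from aldehyde 19 (Mukaiyama aldol for C4–C5, thionocarbonate, acyl chloride addition); 19 comes from alkynyl sulfone 12 (methyl addition, formaldehyde trap, sulfinate displacement).
5. Sulfone 12 comes from allylic phosphate 6, where a Cu-catalysed SN2′ alkynylation sets C9 and the C8=C12 alkene together; 6 is built from but-2-yne-1,4-diol by directed carbomagnesiation.

Key step: step 14

Remark on the chemistry: drimane numbering of the target is used for the corresponding atoms of all intermediates (C3 carries the ester, C4 the two methyl groups, C5 and C10 are the ring-fusion carbons, C8 carries the methylene C12, C9 the CH2O carbon C11). The target is the (3R,5S,9R,10R) isomer. The geometry of the C10=C1 alkene and the configurations at the carbinol, chloro and sulfonyl carbons of intermediates do not affect the outcome; these centres are carried as mixtures.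

**Route**

Step 1
Reactants: 1 but-2-yne-1,4-diol
Product: 2 4-[(tert-butyldiphenylsilyl)oxy]but-2-yn-1-ol
Conditions: TBDPSCl, imidazole, DMF, 0 °C to rt (diol in excess)
Reagents that add atoms: tert-butyl(chloro)diphenylsilane, CC(C)(C)[Si](Cl)(c1ccccc1)c1ccccc1
Why: Monosilylation of a symmetrical diol used in excess (silyl ether formation) should give the mono-ether, and no stereocentre is involved.

Step 2
Reactants: 2 4-[(tert-butyldiphenylsilyl)oxy]but-2-yn-1-ol; 3 2-(2-bromoethyl)-1,3-dioxolane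
Product: 5 (2E)-4-[(tert-butyldiphenylsilyl)oxy]-2-[2-(1,3-dioxolan-2-yl)ethyl]but-2-en-1-ol, via Grignard reagent 4 (not isolated)
Conditions: 3, Mg, THF, rt; then 2, CuI (10 mol %), THF/Et2O, −20 °C to rt; aq NH4Cl
Reagents that add atoms: 2-(2-bromoethyl)-1,3-dioxolane (3, as its Grignard reagent 4), BrCCC1OCCO1
Why: Copper-catalysed anti-carbomagnesiation of a propargylic alcohol, in which the magnesium alkoxide directs the alkyl group to the carbon next to CH2OH and the chelated alkenylmagnesium is protonated with retention, should give the E trisubstituted alkene.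

Step 3
Reactants: 5 (2E)-4-[(tert-butyldiphenylsilyl)oxy]-2-[2-(1,3-dioxolan-2-yl)ethyl]but-2-en-1-ol
Product: 6 (2E)-4-[(tert-butyldiphenylsilyl)oxy]-2-[2-(1,3-dioxolan-2-yl)ethyl]but-2-en-1-yl diethyl phosphate
Conditions: ClP(O)(OEt)2, pyridine, DMAP (cat.), CH2Cl2, 0 °C
Reagents that add atoms: diethyl chlorophosphate, CCOP(=O)(Cl)OCC
Why: O-Phosphorylation of the primary allylic alcohol provides the leaving group for allylic substitution.

Step 4
Reactants: 6 allylic phosphate; 7 ethynyltrimethylsilane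
Product: 8 tert-butyl({(2R)-2-[4-(1,3-dioxolan-2-yl)but-1-en-2-yl]-4-(trimethylsilyl)but-3-yn-1-yl}oxy)diphenylsilane
Conditions: CuCl (10 mol %), chiral N-heterocyclic carbene ligand (from its imidazolinium salt, 12 mol %), LiOtBu, THF, 0 °C
Reagents that add atoms: ethynyltrimethylsilane (7), C#C[Si](C)(C)C
Why: Copper-catalysed enantioselective allylic alkylation of a terminal alkyne (SN2′, γ-selective) should attack the CH2OSi-bearing alkene carbon, which creates the C9 stereocentre under ligand control (ligand enantiomer chosen for R) and moves the double bond to the exocyclic C8=C12 position.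

Step 5
Reactants: 8 silylated enyne
Product: 9 tert-butyl({(2R)-2-[4-(1,3-dioxolan-2-yl)but-1-en-2-yl]but-3-yn-1-yl}oxy)diphenylsilane
Conditions: K2CO3, MeOH, rt
Reagents that add atoms: none
Why: Base-mediated protodesilylation of the alkynylsilane should leave the hindered silyl ether and the acetal untouched.

Step 6
Reactants: 9 terminal alkyne
Product: 11 tert-butyl({(2R)-2-[4-(1,3-dioxolan-2-yl)but-1-en-2-yl]-4-(phenylsulfanyl)but-3-yn-1-yl}oxy)diphenylsilane, via lithium acetylide 10 (not isolated)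
Conditions: n-BuLi, THF, −78 °C; then PhSSPh, −78 °C to 0 °C
Reagents that add atoms: diphenyl disulfide, c1ccc(SSc2ccccc2)cc1
Why: Deprotonation of the terminal alkyne (far more acidic than the C9–H) and sulfenylation of the acetylide with the disulfide should give the alkynyl sulfide.

Step 7
Reactants: 11 alkynyl sulfide
Product: 12 tert-butyl({(2R)-2-[4-(1,3-dioxolan-2-yl)but-1-en-2-yl]-4-(phenylsulfonyl)but-3-yn-1-yl}oxy)diphenylsilane
Conditions: H2O2 (30 % aq), (NH4)6Mo7O24·4H2O (10 mol %), EtOH, 0 °C to rt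
Reagents that add atoms: hydrogen peroxide, OO
Why: Molybdate-catalysed oxidation of sulfide to sulfone is chemoselective for sulfur over the isolated 1,1-disubstituted alkene.

Step 8
Reactants: 12 alkynyl sulfone; 13 methylmagnesium bromide; 14 formaldehyde
Product: 16 (2Z,4R)-5-[(tert-butyldiphenylsilyl)oxy]-4-[4-(1,3-dioxolan-2-yl)but-1-en-2-yl]-3-methyl-2-(phenylsulfonyl)pent-2-en-1-ol, via alkenylmagnesium bromide 15 (not isolated)
Conditions: MeMgBr, CuBr·SMe2 (20 mol %), THF, −78 °C; then HCHO (gas, from cracked paraformaldehyde), −78 °C to 0 °C; aq NH4Cl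
Reagents that add atoms: methylmagnesium bromide (13), C[Mg]Br; formaldehyde (14), C=O
Why: Copper-catalysed conjugate syn-carbometalation of the alkynyl sulfone should place the methyl group on C10, and trapping of the α-sulfonyl alkenylmagnesium with formaldehyde adds C2; the low temperature should keep the propargylic C9–H untouched.

Step 9
Reactants: 16 allylic alcohol
Product: 18 tert-butyl({(2R,3Z)-2-[4-(1,3-dioxolan-2-yl)but-1-en-2-yl]-3-methyl-4,5-bis(phenylsulfonyl)pent-3-en-1-yl}oxy)diphenylsilane, via allylic mesylate 17 (not isolated)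
Conditions: MsCl, Et3N, CH2Cl2, −20 °C; then PhSO2Na, n-Bu4NI (cat.), DMF, rt
Reagents that add atoms: sodium benzenesulfinate, [Na+].[O-]S(=O)c1ccccc1 (methanesulfonyl chloride, CS(=O)(=O)Cl, leaves atoms only in 17)
Why: Mesylation and SN2 displacement by sulfinate (S-alkylation) should give the allyl sulfone, which puts a radical leaving group on C2.

Step 10
Reactants: 18 bis-sulfone acetal
Product: 19 (5R,6Z)-5-{[(tert-butyldiphenylsilyl)oxy]methyl}-6-methyl-4-methylidene-7,8-bis(phenylsulfonyl)oct-6-enal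
Conditions: PPTS, acetone/H2O (4:1), 60 °C
Reagents that add atoms: water, O
Why: Acid-catalysed acetal hydrolysis should release the C5 aldehyde while the silyl ether and sulfones survive.

Step 11
Reactants: 19 aldehyde; 20 trimethyl[(2-methylprop-1-en-1-yl)oxy]silane
Product: 22 (7R,8Z)-7-{[(tert-butyldiphenylsilyl)oxy]methyl}-3-hydroxy-2,2,8-trimethyl-6-methylidene-9,10-bis(phenylsulfonyl)dec-8-enal (both carbinol epimers), via trimethylsilyl ether 21 (not isolated)
Conditions: Sc(OTf)3 (5 mol %), CH2Cl2, −78 °C; then 1 M HCl, THF, 0 °C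
Reagents that add atoms: trimethyl[(2-methylprop-1-en-1-yl)oxy]silane (20), CC(C)=CO[Si](C)(C)C
Why: Lewis-acid-catalysed Mukaiyama aldol addition should build the C4–C5 bond and deliver C3 as a non-enolisable aldehyde, and the carbinol configuration at C5 is irrelevant because C5 later becomes a radical.

Step 12
Reactants: 22 β-hydroxy aldehyde
Product: 23 O-phenyl thionocarbonate of 22 at the C5 oxygen (both epimers)
Conditions: PhOC(S)Cl, pyridine, DMAP (cat.), CH2Cl2, 0 °C to rt
Reagents that add atoms: O-phenyl chlorothionoformate, S=C(Cl)Oc1ccccc1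
Why: Acylation of the secondary alcohol with the chlorothionoformate gives a Barton–McCombie-type radical precursor at C5.

Step 13
Reactants: 23 thionocarbonate aldehyde; 24 3-methylbutanoyl chloride
Product: 25 (7R,8Z)-1-chloro-7-{[(tert-butyldiphenylsilyl)oxy]methyl}-2,2,8-trimethyl-6-methylidene-3-[(phenoxycarbonothioyl)oxy]-9,10-bis(phenylsulfonyl)dec-8-en-1-yl 3-methylbutanoate (mixture at the chloro and thionocarbonate carbons)
Conditions: ZnCl2 (5 mol %), CH2Cl2, 0 °C
Reagents that add atoms: 3-methylbutanoyl chloride (24), CC(C)CC(=O)Cl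
Why: Lewis-acid-catalysed addition of an acyl chloride across the aldehyde C=O (1-chloroalkyl ester formation) places the final ester on the C3 oxygen and a radical precursor on C3.

Step 14
Reactants: 25 acyclic chloroalkyl ester
Product: 27 (1RS,3R,5R,9R,10R)-11-[(tert-butyldiphenylsilyl)oxy]-1-(phenylsulfonyl)drim-8(12)-en-3-yl 3-methylbutanoate, via monocyclic vinyl sulfone 26 (not isolated)
Conditions: Bu3SnH (2.3 equiv, syringe pump), AIBN (0.3 equiv), PhH (0.005 M), 80 °C
Reagents that add atoms: none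
Why: Proposed new method: Bu3Sn• adds to the thionocarbonate and C5–O scission gives the C5 radical, which closes ring B by 6-exo-trig attack on C10 (the β-carbon of the vinyl sulfone); the adduct radical at C1 expels PhSO2• from C2 and leaves a 2-sulfonyl-1-alkene (C1=C2) in 26, after which Bu3Sn• abstracts the less reactive chlorine at C3 and the α-acyloxy radical closes ring A by 6-endo-trig attack on C2, the α-sulfonyl radical finally taking hydrogen from Bu3SnH. The closest known reaction types are radical allylation with allyl sulfones (addition then β-fragmentation), additions of glycosyl-type α-acyloxy radicals to vinyl sulfones, and tandem radical annulations with 2-substituted allyl transfer reagents; what is new is their union in a (3+3) bicyclization. C10 is controlled by the C9 stereocentre: allylic 1,3-strain holds the C9–H in the plane of the tetrasubstituted alkene, so in the chair transition state CH2OSi is equatorial, C1 becomes equatorial and the methyl axial, and the C4 substituent on the C5 radical takes the equatorial position, which gives the trans ring fusion. C3 is set in the second closure, where the acyloxy group should take the equatorial position of the chair that forms on the rigid ring B. The step needs the thionocarbonate to react before the C–Cl bond (secured by the rate difference and slow stannane addition), 6-exo closure to beat 1,5-hydrogen transfer from C9–H (secured by sulfone activation of C10), and 6-endo over 5-exo in the second closure (secured by the polarity of the vinyl sulfone and the quaternary C10 beside C1).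

Step 15
Reactants: 27 bicyclic sulfone
Product: 28 (3R,5S,9R,10R)-11-[(tert-butyldiphenylsilyl)oxy]drim-8(12)-en-3-yl 3-methylbutanoate
Conditions: SmI2, HMPA, THF, −20 °C; MeOH
Reagents that add atoms: none
Why: Reductive desulfonylation (electron transfer, C–S cleavage, protonation) should remove the relay sulfone at C1 without touching a stereocentre of the target.

Step 16
Reactants: 28 silyl ether
Product: 29 (3R,5S,9R,10R)-11-hydroxydrim-8(12)-en-3-yl 3-methylbutanoate
Conditions: TBAF, AcOH, THF, rt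
Reagents that add atoms: none
Why: Fluoride-mediated cleavage of the silyl ether, buffered with acetic acid so that the ester is not attacked, should free the primary alcohol.

Step 17
Reactants: 29 primary alcohol; 30 7-hydroxy-2H-chromen-2-one (umbelliferone)
Product: 31 (3R,5S,9R,10R)-11-[(2-oxo-2H-chromen-7-yl)oxy]drim-8(12)-en-3-yl 3-methylbutanoate (CNP0295317.1)
Conditions: PPh3, DIAD, toluene, 0 °C to 60 °C
Reagents that add atoms: 7-hydroxy-2H-chromen-2-one (30), Oc1ccc2ccc(=O)oc2c1
Why: Mitsunobu etherification of the primary alcohol with the phenol should form the C11 aryl ether without touching any stereocentre.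

**Compound list**

1 | but-2-yne-1,4-diol | OCC#CCO | starting material
2 | 4-[(tert-butyldiphenylsilyl)oxy]but-2-yn-1-ol | OCC#CCO[Si](c1ccccc1)(c1ccccc1)C(C)(C)C | intermediate
3 | 2-(2-bromoethyl)-1,3-dioxolane | BrCCC1OCCO1 | starting material
4 | [2-(1,3-dioxolan-2-yl)ethyl]magnesium bromide | Br[Mg]CCC1OCCO1 | intermediate
5 | (2E)-4-[(tert-butyldiphenylsilyl)oxy]-2-[2-(1,3-dioxolan-2-yl)ethyl]but-2-en-1-ol | OC/C(CCC1OCCO1)=C/CO[Si](c1ccccc1)(c1ccccc1)C(C)(C)C | intermediate
6 | (2E)-4-[(tert-butyldiphenylsilyl)oxy]-2-[2-(1,3-dioxolan-2-yl)ethyl]but-2-en-1-yl diethyl phosphate | CCOP(=O)(OCC)OC/C(CCC1OCCO1)=C/CO[Si](c1ccccc1)(c1ccccc1)C(C)(C)C | intermediate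
7 | ethynyltrimethylsilane | C#C[Si](C)(C)C | starting material
8 | tert-butyl({(2R)-2-[4-(1,3-dioxolan-2-yl)but-1-en-2-yl]-4-(trimethylsilyl)but-3-yn-1-yl}oxy)diphenylsilane | C[Si](C)(C)C#C[C@@H](C(=C)CCC1OCCO1)CO[Si](c1ccccc1)(c1ccccc1)C(C)(C)C | intermediate
9 | tert-butyl({(2R)-2-[4-(1,3-dioxolan-2-yl)but-1-en-2-yl]but-3-yn-1-yl}oxy)diphenylsilane | C#C[C@@H](C(=C)CCC1OCCO1)CO[Si](c1ccccc1)(c1ccccc1)C(C)(C)C | intermediate
10 | lithium acetylide of 9 | [Li]C#C[C@@H](C(=C)CCC1OCCO1)CO[Si](c1ccccc1)(c1ccccc1)C(C)(C)C | intermediate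
11 | tert-butyl({(2R)-2-[4-(1,3-dioxolan-2-yl)but-1-en-2-yl]-4-(phenylsulfanyl)but-3-yn-1-yl}oxy)diphenylsilane | C(#C[C@@H](C(=C)CCC1OCCO1)CO[Si](c1ccccc1)(c1ccccc1)C(C)(C)C)Sc1ccccc1 | intermediate
12 | tert-butyl({(2R)-2-[4-(1,3-dioxolan-2-yl)but-1-en-2-yl]-4-(phenylsulfonyl)but-3-yn-1-yl}oxy)diphenylsilane | C(#C[C@@H](C(=C)CCC1OCCO1)CO[Si](c1ccccc1)(c1ccccc1)C(C)(C)C)S(=O)(=O)c1ccccc1 | intermediate
13 | methylmagnesium bromide | C[Mg]Br | starting material
14 | formaldehyde (from paraformaldehyde) | C=O | starting material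
15 | (Z)-alkenylmagnesium bromide from syn addition of methyl and MgBr across the triple bond of 12 (MgBr on the sulfonyl-bearing carbon) | C/C(=C(\[Mg]Br)S(=O)(=O)c1ccccc1)[C@@H](C(=C)CCC1OCCO1)CO[Si](c1ccccc1)(c1ccccc1)C(C)(C)C | intermediate
16 | (2Z,4R)-5-[(tert-butyldiphenylsilyl)oxy]-4-[4-(1,3-dioxolan-2-yl)but-1-en-2-yl]-3-methyl-2-(phenylsulfonyl)pent-2-en-1-ol | C/C(=C(\CO)S(=O)(=O)c1ccccc1)[C@@H](C(=C)CCC1OCCO1)CO[Si](c1ccccc1)(c1ccccc1)C(C)(C)C | intermediate
17 | methanesulfonate of 16 | C/C(=C(\COS(C)(=O)=O)S(=O)(=O)c1ccccc1)[C@@H](C(=C)CCC1OCCO1)CO[Si](c1ccccc1)(c1ccccc1)C(C)(C)C | intermediate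
18 | tert-butyl({(2R,3Z)-2-[4-(1,3-dioxolan-2-yl)but-1-en-2-yl]-3-methyl-4,5-bis(phenylsulfonyl)pent-3-en-1-yl}oxy)diphenylsilane | C/C(=C(\CS(=O)(=O)c1ccccc1)S(=O)(=O)c1ccccc1)[C@@H](C(=C)CCC1OCCO1)CO[Si](c1ccccc1)(c1ccccc1)C(C)(C)C | intermediate
19 | (5R,6Z)-5-{[(tert-butyldiphenylsilyl)oxy]methyl}-6-methyl-4-methylidene-7,8-bis(phenylsulfonyl)oct-6-enal | C/C(=C(\CS(=O)(=O)c1ccccc1)S(=O)(=O)c1ccccc1)[C@@H](C(=C)CCC=O)CO[Si](c1ccccc1)(c1ccccc1)C(C)(C)C | intermediate
20 | trimethyl[(2-methylprop-1-en-1-yl)oxy]silane | CC(C)=CO[Si](C)(C)C | starting material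
21 | trimethylsilyl ether of aldol 22 | C/C(=C(\CS(=O)(=O)c1ccccc1)S(=O)(=O)c1ccccc1)[C@@H](C(=C)CCC(O[Si](C)(C)C)C(C)(C)C=O)CO[Si](c1ccccc1)(c1ccccc1)C(C)(C)C | intermediate
22 | (7R,8Z)-7-{[(tert-butyldiphenylsilyl)oxy]methyl}-3-hydroxy-2,2,8-trimethyl-6-methylidene-9,10-bis(phenylsulfonyl)dec-8-enal (both carbinol epimers) | C/C(=C(\CS(=O)(=O)c1ccccc1)S(=O)(=O)c1ccccc1)[C@@H](C(=C)CCC(O)C(C)(C)C=O)CO[Si](c1ccccc1)(c1ccccc1)C(C)(C)C | intermediate
23 | O-phenyl thionocarbonate of 22 at the C5 oxygen (both epimers) | C/C(=C(\CS(=O)(=O)c1ccccc1)S(=O)(=O)c1ccccc1)[C@@H](C(=C)CCC(OC(=S)Oc1ccccc1)C(C)(C)C=O)CO[Si](c1ccccc1)(c1ccccc1)C(C)(C)C | intermediate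
24 | 3-methylbutanoyl chloride | CC(C)CC(=O)Cl | starting material
25 | (7R,8Z)-1-chloro-7-{[(tert-butyldiphenylsilyl)oxy]methyl}-2,2,8-trimethyl-6-methylidene-3-[(phenoxycarbonothioyl)oxy]-9,10-bis(phenylsulfonyl)dec-8-en-1-yl 3-methylbutanoate (mixture at C1 and C3 of the chain) | C/C(=C(\CS(=O)(=O)c1ccccc1)S(=O)(=O)c1ccccc1)[C@@H](C(=C)CCC(OC(=S)Oc1ccccc1)C(C)(C)C(Cl)OC(=O)CC(C)C)CO[Si](c1ccccc1)(c1ccccc1)C(C)(C)C | intermediate
26 | 1-chloro-2-methyl-2-{(1S,2R,3R)-3-{[(tert-butyldiphenylsilyl)oxy]methyl}-2-methyl-4-methylidene-2-[1-(phenylsulfonyl)ethenyl]cyclohexyl}propyl 3-methylbutanoate (ring B closed; chloro carbon as mixture) | C=C1CC[C@H](C(C)(C)C(Cl)OC(=O)CC(C)C)[C@@](C)(C(=C)S(=O)(=O)c2ccccc2)[C@@H]1CO[Si](c1ccccc1)(c1ccccc1)C(C)(C)C | intermediate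
27 | (1RS,3R,5R,9R,10R)-11-[(tert-butyldiphenylsilyl)oxy]-1-(phenylsulfonyl)drim-8(12)-en-3-yl 3-methylbutanoate | C=C1CC[C@@H]2C(C)(C)[C@H](OC(=O)CC(C)C)CC(S(=O)(=O)c3ccccc3)[C@@]2(C)[C@@H]1CO[Si](c1ccccc1)(c1ccccc1)C(C)(C)C | intermediate
28 | (3R,5S,9R,10R)-11-[(tert-butyldiphenylsilyl)oxy]drim-8(12)-en-3-yl 3-methylbutanoate | C=C1CC[C@@H]2C(C)(C)[C@H](OC(=O)CC(C)C)CC[C@@]2(C)[C@@H]1CO[Si](c1ccccc1)(c1ccccc1)C(C)(C)C | intermediate
29 | (3R,5S,9R,10R)-11-hydroxydrim-8(12)-en-3-yl 3-methylbutanoate | C=C1CC[C@@H]2C(C)(C)[C@H](OC(=O)CC(C)C)CC[C@@]2(C)[C@@H]1CO | intermediate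
30 | 7-hydroxy-2H-chromen-2-one (umbelliferone) | Oc1ccc2ccc(=O)oc2c1 | starting material
31 | (3R,5S,9R,10R)-11-[(2-oxo-2H-chromen-7-yl)oxy]drim-8(12)-en-3-yl 3-methylbutanoate | C=C1CC[C@@H]2C(C)(C)[C@H](OC(=O)CC(C)C)CC[C@@]2(C)[C@@H]1COc1ccc2ccc(=O)oc2c1 | target

**Step count and risks**

Total step count: 17. Longest linear sequence: 17 steps (1 to 31).

Steps most likely to fail:

1. Step 14 (key step, proposed new method). The C5 radical may take the doubly allylic C9–H by 1,5-hydrogen transfer instead of closing ring B. The C3 radical may form and be reduced before the vinyl sulfone exists, or the stannyl radical may hydrostannylate the vinyl sulfone. Facial control at C3 in the second closure may be poor. The fallback uses known reactions and closes one ring at a time; it sets out from aldehyde 23 and returns at 27. The aldehyde is masked as the dimethyl acetal F1 (HC(OMe)3, PPTS, MeOH). Bu3SnH and AIBN then perform only the first event, the 6-exo cyclization of the C5 radical onto the allyl sulfone with loss of PhSO2•, to give the monocyclic vinyl sulfone acetal F2. Mild hydrolysis (PPTS, acetone/H2O) gives the monocyclic aldehyde F3. SmI2 (t-BuOH, THF, −78 °C) closes ring A by ketyl–olefin addition to the vinyl sulfone and gives the 3-hydroxy sulfone F4. Acylation with 3-methylbutanoyl chloride 24 (DMAP, pyridine) then gives 27.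

2. Step 4. On a 2-substituted allylic phosphate the substitution may lose γ-regioselectivity or enantioselectivity, and the alkynylsilane may be desilylated by the alkoxide base. The fallback sets out from allylic alcohol 5 and returns at 8. Sharpless asymmetric epoxidation (Ti(OiPr)4, L-(+)-diethyl tartrate, t-BuOOH, CH2Cl2, −20 °C) should give the (2S,3S)-epoxy alcohol F5. Opening at C3 with inversion by the alkynylalane made from 7, n-BuLi and Et2AlCl gives the (2R,3R)-1,2-diol F6. Thiocarbonyldiimidazole converts it into the cyclic thionocarbonate F7, and Corey–Winter olefination (P(OMe)3, 110 °C) forms the 1,1-disubstituted alkene, which is 8.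

3. Step 17. Substitution at the β-branched, neopentyl-like C11 may be too slow, so that the activated alcohol is consumed by side reactions of the betaine. The fallback sets out from alcohol 29 and returns at 31. The alcohol is converted into the triflate F8 (Tf2O, pyridine, CH2Cl2, −78 °C), which is displaced by the cesium salt of 30 (Cs2CO3, DMF, rt).

**Further compounds**

F1 | step 14 | dimethyl acetal of aldehyde 23 | C/C(=C(\CS(=O)(=O)c1ccccc1)S(=O)(=O)c1ccccc1)[C@@H](C(=C)CCC(OC(=S)Oc1ccccc1)C(C)(C)C(OC)OC)CO[Si](c1ccccc1)(c1ccccc1)C(C)(C)C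
F2 | step 14 | monocyclic vinyl sulfone dimethyl acetal (ring B closed, configured as 26) | C=C1CC[C@H](C(C)(C)C(OC)OC)[C@@](C)(C(=C)S(=O)(=O)c2ccccc2)[C@@H]1CO[Si](c1ccccc1)(c1ccccc1)C(C)(C)C
F3 | step 14 | monocyclic vinyl sulfone aldehyde (configured as 26) | C=C1CC[C@H](C(C)(C)C=O)[C@@](C)(C(=C)S(=O)(=O)c2ccccc2)[C@@H]1CO[Si](c1ccccc1)(c1ccccc1)C(C)(C)C
F4 | step 14 | (1RS,3R,5R,9R,10R)-11-[(tert-butyldiphenylsilyl)oxy]-1-(phenylsulfonyl)drim-8(12)-en-3-ol | C=C1CC[C@@H]2C(C)(C)[C@H](O)CC(S(=O)(=O)c3ccccc3)[C@@]2(C)[C@@H]1CO[Si](c1ccccc1)(c1ccccc1)C(C)(C)C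
F5 | step 4 | {(2S,3S)-3-{[(tert-butyldiphenylsilyl)oxy]methyl}-2-[2-(1,3-dioxolan-2-yl)ethyl]oxiran-2-yl}methanol | OC[C@]1(CCC2OCCO2)O[C@H]1CO[Si](c1ccccc1)(c1ccccc1)C(C)(C)C
F6 | step 4 | (2R,3R)-3-{[(tert-butyldiphenylsilyl)oxy]methyl}-2-[2-(1,3-dioxolan-2-yl)ethyl]-5-(trimethylsilyl)pent-4-yne-1,2-diol | C[Si](C)(C)C#C[C@@H]([C@@](O)(CO)CCC1OCCO1)CO[Si](c1ccccc1)(c1ccccc1)C(C)(C)C
F7 | step 4 | cyclic thionocarbonate (1,3-dioxolane-2-thione) of diol F6 | C[Si](C)(C)C#C[C@@H]([C@]1(CCC2OCCO2)COC(=S)O1)CO[Si](c1ccccc1)(c1ccccc1)C(C)(C)C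
F8 | step 17 | trifluoromethanesulfonate of alcohol 29 | C=C1CC[C@@H]2C(C)(C)[C@H](OC(=O)CC(C)C)CC[C@@]2(C)[C@@H]1COS(=O)(=O)C(F)(F)F
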